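**Assumption:** ent-kaurane atom numbers (C1–C20, no C8–C9 bond) are used for every intermediate; stereocentres that are erased later (C8 in 7, C9 in 11/12, C16 up to 15) are drawn as the expected isomer or left undefined.

## Retrosynthetic overview

1. The C7–O bond is made last, by a singlet-oxygen ene reaction on a macrocyclic (E)-2-alkylidenecyclopentanone; this also moves the alkene into ring D (C8=C14). The C11–OAc comes from oxidation of the C9 ketone enolate.
2. The ten-membered ring is closed at C9–C10 by a catalytic asymmetric carbonyl–ene macrocyclisation (new), which also creates the C10 quaternary centre; C5–H then comes from hydroxyl-directed hydrogenation.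
3. The open precursor comes from Horner–Wadsworth–Emmons union (C7=C8) of β-homocyclocitral (ring A, C1–C7, C10, C18–C20) with a ring D β-keto phosphonate.
4. The ring D piece comes from copper-catalysed asymmetric conjugate addition to cyclopent-2-enone (sets C13) with formaldehyde trapping (C17).
5. Ring order: ring D and ring A are bought; the ten-membered ring is formed in step 5.

## Route

Step 1
Reactants: 1 cyclopent-2-en-1-one; 2 [2-(1,3-dioxolan-2-yl)ethyl]magnesium bromide
Product: 5 (2R,3R)-2-{[(tert-butyldimethylsilyl)oxy]methyl}-3-[2-(1,3-dioxolan-2-yl)ethyl]cyclopentan-1-one, via magnesium enolate 3 (not isolated), via hydroxymethyl ketone 4 (not isolated)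
Conditions: CuBr·SMe2 (5 mol %), (R)-1-[(S)-2-(diphenylphosphino)ferrocenyl]ethyldicyclohexylphosphine (6 mol %; antipode chosen for 13R), tBuOMe, −75 °C; HCHO (gas), −75 → −40 °C; aq NH4Cl; crude: TBSCl, imidazole, DMF, 0 °C
Reagents that add atoms: formaldehyde, C=O; tert-butyldimethylsilyl chloride, CC(C)(C)[Si](C)(C)Cl
Why: Copper-catalysed asymmetric conjugate addition of a Grignard reagent (Feringa type) sets C13, the enolate is trapped regiospecifically at C16 by formaldehyde (aldol, trans to the C13 chain), and silylation masks the future C17 methylene; C16 is erased in step 8.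

Step 2
Reactants: 5 silyl ether ketone
Product: 7 diethyl {(3R,4R)-3-{[(tert-butyldimethylsilyl)oxy]methyl}-4-[2-(1,3-dioxolan-2-yl)ethyl]-2-oxocyclopentyl}phosphonate (C8 epimers), via enol phosphate 6 (not isolated)
Conditions: LiN(iPr)2, THF, −78 °C; ClP(O)(OEt)2; then LiN(iPr)2 (2.2 equiv), −78 → 0 °C; AcOH
Reagents that add atoms: diethyl chlorophosphate, CCOP(=O)(Cl)OCC
Why: Kinetic enolisation at the unhindered C8 methylene, O-phosphorylation and base-induced 1,3-phosphoryl O→C shift (Wiemer vinyl phosphate to β-keto phosphonate rearrangement) place the phosphonate on C8; the C8 centre becomes sp2 in step 3.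

Step 3
Reactants: 7 β-keto phosphonate; 8 β-homocyclocitral, (2,6,6-trimethylcyclohex-1-en-1-yl)acetaldehyde
Product: 9 (2R,3R,5E)-2-{[(tert-butyldimethylsilyl)oxy]methyl}-3-[2-(1,3-dioxolan-2-yl)ethyl]-5-[2-(2,6,6-trimethylcyclohex-1-en-1-yl)ethylidene]cyclopentan-1-one
Conditions: LiCl, iPr2NEt, MeCN, 0 °C → rt
Reagents that add atoms: none
Why: Horner–Wadsworth–Emmons olefination under Masamune–Roush conditions gives the (E)-2-alkylidenecyclopentanone (C6 anti to the carbonyl) and is mild enough to leave the skipped C5=C10 alkene and the β-silyloxy ketone alone.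

Step 4
Reactants: 9 dioxolane enone
Product: 10 3-[(1R,2R,4E)-2-{[(tert-butyldimethylsilyl)oxy]methyl}-3-oxo-4-[2-(2,6,6-trimethylcyclohex-1-en-1-yl)ethylidene]cyclopentyl]propanal
Conditions: In(OTf)3 (2 mol %), wet acetone, rt
Reagents that add atoms: water, O
Why: Mild Lewis-acid transacetalisation frees the C9 aldehyde without cleaving the silyl ether or isomerising the enone.

Step 5
Reactants: 10 enone aldehyde
Product: 11 macrocyclic dienone (5Z,7E,9S,10R,13R,16R): ring A, ten-membered ring and ring D; 9-OH, C5=C6 and C7=C8, C15 ketone, 16-CH2OTBS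
Conditions: (S,S)-IDPi confined imidodiphosphorimidate Brønsted acid (5 mol %; antipode matched to C13), 4 Å MS, cyclohexane/CH2Cl2, 2 mM (syringe pump), 0 °C → rt
Reagents that add atoms: none
Why: Proposed new method: the confined chiral acid activates the C9 aldehyde inside its pocket and the electron-rich tetrasubstituted C5=C10 alkene attacks through C10 (C5 is blocked by the gem-dimethyl group) in a chair-like six-centre ene transition state that passes the C6–H (allylic and γ to the enone, hence weakened) to oxygen, so the C9–C10 bond, the ten-membered ring and the C10 quaternary centre form in one step with C5=C6 left conjugated; the U-turn of the (E)-enone and high dilution favour ring closure, the catalyst fixes the C10 face (10R; C20 pseudo-axial and C11 pseudo-equatorial give 9S), and the closest known reaction type is the chiral imidodiphosphate-catalysed asymmetric intramolecular carbonyl–ene cyclisation to five- and six-membered rings, together with Me2AlCl-promoted ene macrocyclisations.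

Step 6
Reactants: 11 macrocyclic dienone
Product: 12 macrocyclic hydroxy enone (5R,9S,10R,13R,16R,7E): 9-OH, C7=C8, C15 ketone, 16-CH2OTBS
Conditions: [Ir(cod)(PCy3)(py)]PF6 (10 mol %), H2 (1 atm), CH2Cl2, 0 °C
Reagents that add atoms: none
Why: Hydroxyl-directed hydrogenation: the C9–OH binds iridium and hydrogen is delivered to the nearby C5=C6 bond on the face syn to C9, which is also the face away from the axial C4/C10 methyl groups; this sets C5 (H5 cis to C9, trans to C20) and leaves the undirected C7=C8 enone bond.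

Step 7
Reactants: 12 macrocyclic hydroxy enone
Product: 13 macrocyclic diketone (5R,10R,13R,16R,7E): C9 and C15 ketones, C7=C8, 16-CH2OTBS
Conditions: Dess–Martin periodinane, NaHCO3, CH2Cl2, rt
Reagents that add atoms: none
Why: Dess–Martin oxidation converts the hindered secondary alcohol to the C9 ketone under neutral conditions and removes the C9 stereocentre.

Step 8
Reactants: 13 macrocyclic diketone
Product: 16 bis-exocyclic dienone (5R,10R,13R,7E): C16=C17 and C7=C8 on the C15 ketone with C9 ketone, via primary alcohol 14 (not isolated), via mesylate 15 (not isolated)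
Conditions: HF·pyridine, THF, 0 °C → rt; aq NaHCO3; crude: MsCl, Et3N, CH2Cl2, 0 °C → rt
Reagents that add atoms: none
Why: Desilylation, mesylation and E1cB elimination unveil the C16=C17 methylene and remove C16; the C15 ketone now has no α-hydrogen, which makes step 9 regiochemically clean.

Step 9
Reactants: 16 bis-exocyclic dienone
Product: 19 11-acetoxy dienone (5R,10R,11S,7E; C13 unchanged but labelled S because C11 now bears oxygen), via potassium enolate 17 (not isolated), via potassium alkoxide 18 (not isolated)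
Conditions: KN(SiMe3)2 (1.05 equiv), THF, −78 °C; 2-(phenylsulfonyl)-3-phenyloxaziridine, −78 °C; Ac2O, −78 → 0 °C
Reagents that add atoms: 2-(phenylsulfonyl)-3-phenyloxaziridine, O=S(=O)(c1ccccc1)N1OC1c1ccccc1; acetic anhydride, CC(=O)OC(C)=O
Why: Davis enolate hydroxylation: only the C9 ketone can form an α-enolate (C10 is quaternary, C15 has no α-H), the oxaziridine attacks the outer face of the ring enolate (a rough model indicates this gives 11S), and trapping the alkoxide with Ac2O at low temperature prevents α-ketol shift or oxa-Michael addition.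

Step 10
Reactants: 19 11-acetoxy dienone
Product: 22 target CNP0417044.1 (5R,7R,10R,11S,13R), via allylic hydroperoxide 20 (not isolated), via allylic alcohol 21 (not isolated)
Conditions: O2, tetraphenylporphyrin (1 mol %), white LED, CH2Cl2, 0 °C; Me2S; then Ac2O, pyridine, 0 °C → rt
Reagents that add atoms: oxygen, O=O; acetic anhydride, CC(=O)OC(C)=O
Why: Schenck ene reaction of singlet oxygen with the s-cis exocyclic enone (geminal selectivity: O to C7, H from C14 on the same face) forms the C7–O bond and moves the alkene to C8=C14. Attack on the exposed face, away from the C9–C12 bridge, gives 7R for the E enone; the trisubstituted alkene should react well ahead of C16=C17, and Me2S reduction then acetylation complete the target.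

## Compound list

1 | cyclopent-2-en-1-one | O=C1C=CCC1 | starting material
2 | [2-(1,3-dioxolan-2-yl)ethyl]magnesium bromide | Br[Mg]CCC1OCCO1 | starting material
3 | bromomagnesium C15–C16 enolate from the conjugate addition (C13 as in 5) | Br[Mg]OC1=C[C@H](CCC2OCCO2)CC1 | intermediate (not isolated)
4 | (2R,3R)-3-[2-(1,3-dioxolan-2-yl)ethyl]-2-(hydroxymethyl)cyclopentan-1-one | O=C1[C@@H](CO)[C@H](CCC2OCCO2)CC1 | intermediate (not isolated)
5 | (2R,3R)-2-{[(tert-butyldimethylsilyl)oxy]methyl}-3-[2-(1,3-dioxolan-2-yl)ethyl]cyclopentan-1-one | O=C1[C@@H](CO[Si](C)(C)C(C)(C)C)[C@H](CCC2OCCO2)CC1 | intermediate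
6 | diethyl (4R,5R)-5-{[(tert-butyldimethylsilyl)oxy]methyl}-4-[2-(1,3-dioxolan-2-yl)ethyl]cyclopent-1-en-1-yl phosphate | CCOP(=O)(OCC)OC1=CC[C@@H](CCC2OCCO2)[C@@H]1CO[Si](C)(C)C(C)(C)C | intermediate (not isolated)
7 | diethyl {(3R,4R)-3-{[(tert-butyldimethylsilyl)oxy]methyl}-4-[2-(1,3-dioxolan-2-yl)ethyl]-2-oxocyclopentyl}phosphonate (C8 epimers) | CCOP(=O)(OCC)C1C[C@@H](CCC2OCCO2)[C@H](CO[Si](C)(C)C(C)(C)C)C1=O | intermediate
8 | β-homocyclocitral, (2,6,6-trimethylcyclohex-1-en-1-yl)acetaldehyde | O=CCC1=C(C)CCCC1(C)C | starting material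
9 | (2R,3R,5E)-2-{[(tert-butyldimethylsilyl)oxy]methyl}-3-[2-(1,3-dioxolan-2-yl)ethyl]-5-[2-(2,6,6-trimethylcyclohex-1-en-1-yl)ethylidene]cyclopentan-1-one | O=C1[C@@H](CO[Si](C)(C)C(C)(C)C)[C@H](CCC2OCCO2)C/C1=C\CC3=C(C)CCCC3(C)C | intermediate
10 | 3-[(1R,2R,4E)-2-{[(tert-butyldimethylsilyl)oxy]methyl}-3-oxo-4-[2-(2,6,6-trimethylcyclohex-1-en-1-yl)ethylidene]cyclopentyl]propanal | O=C1[C@@H](CO[Si](C)(C)C(C)(C)C)[C@H](CCC=O)C/C1=C\CC2=C(C)CCCC2(C)C | intermediate
11 | macrocyclic dienone (5Z,7E,9S,10R,13R,16R), 9-OH, 16-CH2OTBS, C15 ketone | CC(C)(C)[Si](C)(C)OC[C@@H]1C(=O)/C2=C/C=C3/C(C)(C)CCC[C@@]3(C)[C@@H](O)CC[C@@H]1C2 | intermediate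
12 | macrocyclic hydroxy enone (5R,9S,10R,13R,16R,7E), 16-CH2OTBS | CC(C)(C)[Si](C)(C)OC[C@@H]1C(=O)/C2=C/C[C@@H]3C(C)(C)CCC[C@@]3(C)[C@@H](O)CC[C@@H]1C2 | intermediate
13 | macrocyclic 9,15-diketone (5R,10R,13R,16R,7E), 16-CH2OTBS | CC(C)(C)[Si](C)(C)OC[C@@H]1C(=O)/C2=C/C[C@@H]3C(C)(C)CCC[C@@]3(C)C(=O)CC[C@@H]1C2 | intermediate
14 | 16-(hydroxymethyl) 9,15-diketone (5R,10R,13R,16R,7E) | OC[C@@H]1C(=O)/C2=C/C[C@@H]3C(C)(C)CCC[C@@]3(C)C(=O)CC[C@@H]1C2 | intermediate (not isolated)
15 | 16-(mesyloxymethyl) 9,15-diketone (5R,10R,13R,16R,7E) | CS(=O)(=O)OC[C@@H]1C(=O)/C2=C/C[C@@H]3C(C)(C)CCC[C@@]3(C)C(=O)CC[C@@H]1C2 | intermediate (not isolated)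
16 | bis-exocyclic dienone (5R,10R,13R,7E): C16=C17, C7=C8, C9 and C15 ketones | C=C1C(=O)/C2=C/C[C@@H]3C(C)(C)CCC[C@@]3(C)C(=O)CC[C@@H]1C2 | intermediate
17 | potassium C9–C11 enolate of 16 | C=C1C(=O)/C2=C/C[C@@H]3C(C)(C)CCC[C@@]3(C)C(O[K])=CC[C@@H]1C2 | intermediate (not isolated)
18 | potassium (11S)-alkoxide of the 11-hydroxy dienone | C=C1C(=O)/C2=C/C[C@@H]3C(C)(C)CCC[C@@]3(C)C(=O)[C@@H](O[K])C[C@@H]1C2 | intermediate (not isolated)
19 | (11S)-11-acetoxy bis-exocyclic dienone (5R,10R,11S,7E) | C=C1C(=O)/C2=C/C[C@@H]3C(C)(C)CCC[C@@]3(C)C(=O)[C@@H](OC(C)=O)C[C@@H]1C2 | intermediate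
20 | (7R)-7-hydroperoxy-11-acetoxy 8(14),16-diene-9,15-dione | C=C1C(=O)C2=C[C@H]1C[C@H](OC(C)=O)C(=O)[C@]1(C)CCCC(C)(C)[C@H]1C[C@H]2OO | intermediate (not isolated)
21 | (7R)-7-hydroxy-11-acetoxy 8(14),16-diene-9,15-dione | C=C1C(=O)C2=C[C@H]1C[C@H](OC(C)=O)C(=O)[C@]1(C)CCCC(C)(C)[C@H]1C[C@H]2O | intermediate (not isolated)
22 | target CNP0417044.1, (5R,7R,10R,11S,13R)-7,11-diacetoxy-8,9-seco-kaura-8(14),16-diene-9,15-dione | C=C1C(=O)C2=C[C@H]1C[C@H](OC(C)=O)C(=O)[C@]1(C)CCCC(C)(C)[C@H]1C[C@H]2OC(C)=O | target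

## Summary

Total step count: 10. Longest linear sequence: 10 steps (from 1).

Steps most likely to fail:

Step 5 (the new ene macrocyclisation; ring closure, regiochemistry at C10 versus C5, and catalyst control of C10 are all unproven). The fallback uses known chemistry, sets out from 7 and returns at 12. Transacetalisation of 7 (In(OTf)3, wet acetone) gives aldehyde phosphonate F1. Chiral phosphoric acid-catalysed allylboration ((R)-TRIP or its antipode, whichever gives 10R; toluene, −30 °C) with (2,6,6-trimethylcyclohex-1-en-1-yl)methyl pinacol boronate F2 (from commercial β-cyclogeraniol, B2pin2, [Pd(MeCN)4](BF4)2) gives homoallylic alcohol F3; the closed chair transition state fixes 9S,10R. Rhodium-catalysed hydroformylation of the exocyclic methylene (Rh(acac)(CO)2, tris(2,4-di-tert-butylphenyl) phosphite, CO/H2) gives the linear aldehyde F4, with H added to C5 anti to the axial methyl groups. Intramolecular Horner–Wadsworth–Emmons ring closure (LiCl, iPr2NEt, MeCN, high dilution) then gives 12.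

Step 9 (facial selectivity at C11 is substrate-controlled and only roughly modelled; γ-deprotonation at C6 may compete). The fallback sets out from 16 and returns at 19. The enolate oxidation is quenched with aq NH4Cl instead of Ac2O; if the alcohol is the (11R)-hydroxy ketone F5, it is inverted by Mitsunobu esterification (AcOH, PPh3, DIAD, THF) to give 19 by SN2 displacement instead of facial control.

Step 10 (ene reaction at C16=C17 or hydrogen abstraction from C6 may compete). The fallback sets out from 19 and returns at 22. The exocyclic methylene is masked by thia-Michael addition of PhSH (Et3N, CH2Cl2) to give sulfide F6. Photo-oxygenation as in step 10 then has a single reactive alkene and oxidises the sulfide to the sulfoxide in the same operation; after Me2S and Ac2O/pyridine this gives sulfoxide diacetate F7. Thermolysis (toluene, 90 °C, CaCO3) expels the sulfenic acid and regenerates C16=C17 to give 22.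

## Further compounds

F1 | step 5 | diethyl {(3R,4R)-3-{[(tert-butyldimethylsilyl)oxy]methyl}-2-oxo-4-(3-oxopropyl)cyclopentyl}phosphonate | CCOP(=O)(OCC)C1C[C@@H](CCC=O)[C@H](CO[Si](C)(C)C(C)(C)C)C1=O
F2 | step 5 | 4,4,5,5-tetramethyl-2-[(2,6,6-trimethylcyclohex-1-en-1-yl)methyl]-1,3,2-dioxaborolane | CC1=C(CB2OC(C)(C)C(C)(C)O2)C(C)(C)CCC1
F3 | step 5 | (9S,10R) homoallylic alcohol with exocyclic C5=C6 methylene and ring D keto phosphonate | CCOP(=O)(OCC)C1C[C@@H](CC[C@H](O)[C@]2(C)CCCC(C)(C)C2=C)[C@H](CO[Si](C)(C)C(C)(C)C)C1=O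
F4 | step 5 | (5R,9S,10R) hydroxy aldehyde (C7 aldehyde) with ring D keto phosphonate | CCOP(=O)(OCC)C1C[C@@H](CC[C@H](O)[C@]2(C)CCCC(C)(C)[C@H]2CC=O)[C@H](CO[Si](C)(C)C(C)(C)C)C1=O
F5 | step 9 | (11R)-11-hydroxy bis-exocyclic dienone | C=C1C(=O)/C2=C/C[C@@H]3C(C)(C)CCC[C@@]3(C)C(=O)[C@H](O)C[C@@H]1C2
F6 | step 10 | 17-(phenylthio) adduct of 19 (C16 epimers) | c1ccc(cc1)SCC1C(=O)/C2=C/C[C@@H]3C(C)(C)CCC[C@@]3(C)C(=O)[C@@H](OC(C)=O)C[C@@H]1C2
F7 | step 10 | 17-(phenylsulfinyl) 7,11-diacetate (C16 and S epimers) | O=S(CC1C(=O)C2=C[C@H]1C[C@H](OC(C)=O)C(=O)[C@]1(C)CCCC(C)(C)[C@H]1C[C@H]2OC(C)=O)c1ccccc1
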